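The runs stem from a simulated flask for substances that don't exist.

**Early lag.** At early times the east run had lost 5.70 % of its substrate by 8.00 min but showed 0.9 % of other capture product, so the product curve trails the substrate curve. I wanted that trailing as a number.

| setting | east | south | north-east | north-west | theta | beta | delta | epsilon | alpha |
|---|---|---|---|---|---|---|---|---|---|
| substrate | 0.067 M | 0.067 M | 0.067 M | 0.10 M | 0.067 M (fed, over 40 min) | 0.067 M | 0.067 M (fed, over 40 min) | 0.067 M (fed, over 10 min) | 0.067 M |
| first nucleophile | 0.134 M | 0.134 M | 0.134 M | 0.134 M | 0.134 M | 0.134 M | 0.134 M | 0.134 M | 0.134 M |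
| second nucleophile | 0.121 M | 0.17 M | 0.27 M | 0.121 M | 0.121 M | 0.121 M | 0.121 M | 0.121 M | 0.121 M |
| temperature | 75 °C | 86 °C | 75 °C | 86 °C |  |  | 80 °C | 80 °C | 80 °C |
| remark | run made earlier | run made earlier | run made earlier | run made earlier | the addition at 60 °C, then warmed to 80 °C; the feed brings no volume worth counting | everything together at the start at 60 °C, warmed to 80 °C at 40 min | all else is in the flask from the start; the feed brings no volume worth counting | all else is in the flask from the start; the feed brings no volume worth counting | everything together at the start |
| time |  |  |  |  | 1.0 h | 1.0 h | 1.0 h | 1.0 h | 1.0 h |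

| run | time / min | other capture product / % | target / % | substrate / % |
|---|---|---|---|---|
| east | 8.00 | 0.9 | 1.4 | 94.3 |
| east | 20.0 | 5.0 | 4.0 | 87.4 |
| east | 40.0 | 13.1 | 4.6 | 76.6 |
| east | 60.0 | 21.3 | 5.3 | 67.8 |
| south | 15.0 | 16.1 | 6.9 | 73.2 |
| south | 30.0 | 35.5 | 7.1 | 51.8 |
| south | 50.0 | 56.4 | 6.3 | 32.7 |
| south | 60.0 | 64.8 | 5.1 | 26.0 |
| north-east | 15.0 | 5.6 | 2.2 | 89.3 |
| north-east | 30.0 | 12.8 | 2.1 | 82.0 |
| north-east | 50.0 | 22.4 | 3.2 | 72.1 |
| north-east | 60.0 | 26.9 | 3.1 | 67.7 |
| north-west | 15.0 | 13.8 | 8.3 | 71.9 |
| north-west | 30.0 | 32.0 | 9.0 | 51.5 |
| north-west | 50.0 | 50.1 | 9.1 | 33.3 |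
| north-west | 60.0 | 57.2 | 9.6 | 26.8 |

(readings scatter by 0.5 percentage points)

- the numbers in the tables scatter with a standard deviation of 0.5 percentage points

* the flask that comes out highest in amount of other capture product, in percent of the substrate charged; "all alike" if 1.5 percentage points covers them all (theta / beta / delta / epsilon / alpha / all alike)
* amount of other capture product at the end, in percent of the substrate charged, theta
* amount of other capture product at the end, in percent of the substrate charged, beta
* amount of other capture product at the end, in percent of the substrate charged, delta
* amount of other capture product at the end, in percent of the substrate charged, epsilon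
* amount of other capture product at the end, in percent of the substrate charged, alpha

**Substrate clock.** Substrate ended alike in east and north-east, which differ in second nucleophile (67.8 % and 67.7 %), and alike in south and north-west, which differ in charge and also in second nucleophile (26.0 % and 26.8 %). So I took a first-order constant k from the last readings: 0.00648 /min at 75 °C and 0.0225 /min at 86 °C. A straight line of ln k against temperature gave 0.0114 /min at 80 °C and 0.00119 /min at 60 °C. That last value lies outside the runs; it spends 4.64 % in 40 min.

**The lag.** Let the hold-up be what has left the substrate without yet being other capture product. If it drains first-order, the hold-up divided by k and by the part of the charge not yet product gives a time: 21.4 min in east, 11.4 min in north-east, 11.6 min in south. My doubt was that north-east's factor of 1.88 falls short of its 2.23 in second nucleophile. But these are differences of scattered readings, so I accepted a pseudo-first-order drain. Scaling south to 0.121 M and interpolating gave 18.9 min: the lag τ, the time by which the product curve trails the substrate-loss curve. At 80 °C I reckoned substrate loss, with a lifetime of 87.7 min, slower than that drain, so I took it as the rate-limiting step.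

**The reckoning.** A feed delays substrate on average by half its length, so I read the loss curve at the end time less that delay less τ. This gave 37.4 % for alpha, 33.7 % for epsilon and 21.3 % for delta. Delta's feed stops 20.0 min before the end, against a lag of 18.9 min, so I held its figure a little low.

**Cold flasks.** Theta and beta have those same 20.0 min hot, too short for a clean shift, so I split them. Of what the cold spent, 65.2 % drains. Of what the hot spends, 38.3 % arrives. That gave 10.5 % for beta and 9.15 % for theta, both low, since I counted no drain in the cold. In this reckoning alpha came highest.

**The result.** The forecast named alpha, with 10 %, 11.5 %, 23 %, 33.5 % and 37 % for theta, beta, delta, epsilon and alpha, and held that “Feeding acts only as a delay”. The flasks gave alpha highest, with 11.0 %, 12.5 %, 23.6 %, 33.7 % and 36.8 % in that order. Theta's figure moves by 5 points at second nucleophile 0.0500 M or 0.280 M, the other amounts and the time held.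

    substrate → intermediate (k = 0.690 /h, Ea = 113 kJ/mol)
    first nucleophile + intermediate ⇌ target (K = 12.0 /M, k = 120 /M/h, Ea = 51.0 kJ/mol, ΔH = −4.00 kJ/mol)
    second nucleophile + intermediate → other capture product (k = 71.0 /M/h, Ea = 54.0 kJ/mol)
    substrate → decomposition product (k = 3.60 × 10⁻⁴ /h, Ea = 128 kJ/mol)
    first nucleophile ⇌ dormant form (K = 0.110, k = 0.580 /h, Ea = 107 kJ/mol, ΔH = 15.0 kJ/mol)
    (constants at 80 °C)

**Alpha, read early.** Alpha read at 40 min instead of at the end has the mean time in the flask that delta has, 40.0 min. The same lag therefore gives 21.3 % for it, the figure I had for delta. That early reading of alpha held 23.6 % of other capture product, 7.66 % of target and 63 % of its substrate, while delta at its end held 23.6 % of other capture product and 64 % of its substrate.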